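# Proposed total synthesis of (2S)-2-heptadecyl-5,7-dihydroxy-6,8-dimethylchroman-4-one (CNP0087661.1, compound 14)

## Analysis of the target

Target 14 has a benzene ring A (C4a, C5, C6, C7, C8, C8a) fused through C4a–C8a to a dihydropyranone ring B (O1, C2, C3, C4, C4a, C8a). C2 carries an unbranched C17 chain and is the only stereocentre (priorities O1 > C3 > C1′ > H, hence S).

C2 is the β-carbon of a β-aryloxy ketone. Any base that enolises C3 can expel O1 and add it back (retro-oxa-Michael/oxa-Michael), which racemises C2. This bond and the two free, easily oxidised phenols at C5 and C7 are the sensitive parts.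

Ring A has no C–H bond. Oxygen sits on C5, C7 and C8a, and carbon sits on C4a (the C4 acyl group), C6 and C8 (methyl groups). The C-dimethylated triphenol from which the usual routes start must itself be made in several steps, because C-methylation of such phenols tends to run on to gem-dimethyl dienones.

The feature used here is that ring A is the enol form of a cyclohexane-1,3,5-trione in which C5–C6(CH3)–C7 and C8a–C8(CH3) are propionate-type units. The unit O1–C8a=C4a–C4=O is a vinylogous ester that can exist without ring A, as a 2,3-dihydropyran-4-one. Ring B with C2 can therefore be finished first under mild conditions. Ring A can then be closed last by a C7–C8 bond between an ester carbon and the CH2 group of a 6-ethyl substituent.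

## Retrosynthetic reasoning

**14 ⇒ 13 ⇒ 12 (cut C7–C8 of ring A).** 14 is written as its trione tautomer 13, and the C7–C8 bond is cut to give dihydropyranone 12.
- This ring bond is chosen because its nucleophile (C8, the CH2 of the 6-ethyl group) is already activated through C4a=C8a by C4=O and C5=O. Its electrophile (C7) can be carried as a plain methyl ester.
- A cut at C4a–C5 would require acylation of an sp2 carbon of a deactivated vinylogous ester.
- A cut at C8–C8a would put C8a at the acid oxidation level, so that ring closure would expel O1.
- The gain is large: no arene starting material, no phenol protecting group, both C-methyl groups in place from the start, and a C2–O1 bond that is never touched.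
- The forward step must achieve C- over O-acylation without enolising C3.

**12 ⇒ 7 + 10, through 11 (cut C4a=C8a and O1–C8a).** C8a is a linchpin carbon bonded to C4a, O1 and C8. At the amide acetal level (10) it can condense with the most acidic CH2 of acyclic 7 and then be captured by the δ-hydroxyl group. One operation closes ring B and installs the ethyl group that later becomes C8 and its methyl group. The C2–O bond is only a spectator.

**10 ⇒ 8, through 9.** The amide acetal comes from the commercial amide by O-methylation and alkoxide addition.

**7 ⇒ 4 + 5, through 6 (cut C4–C4a).** The 3,5-dioxo ester is split at the bond between the acyl carbon C4 and the terminal carbon of keto ester 5. The dianion 6 brings C4a, C5, C6 with its methyl group and C7 in one piece. Strained lactone 4 is an unprotected, activated form of the β-hydroxy acyl unit that opens at the acyl–oxygen bond with retention at C2.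

**4 ⇒ 1 + 2, through 3 (cut C2–C3 and C4–O1).** A catalytic asymmetric formal [2+2] of ketene 3 with aldehyde 1 sets C2 at the very start. It is used on the substrate class (unbranched aliphatic aldehydes) for which this reaction is best suited. C2 plus the C17 chain is the cheap C18 aldehyde.

## Alternatives that were turned down

**Alternative 1:** (textbook) cut O1–C2. Acetophenone A1 would be condensed with 1 to enone A2. A bifunctional amine–thiourea catalyst would then close ring B by an enantioselective 6-endo-trig oxa-Michael addition. It was turned down for these reasons: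
- The bond formed is the very bond that opens in the racemisation path. The addition is reversible under the basic catalysis that drives it, so the enantiopurity is limited by equilibration and not only by the catalyst.
- A β-alkyl enone next to a strongly donating ring is a weak acceptor. An additional ester at C3 and its later removal would probably be needed.
- The aldol step with three free phenols calls for protection and deprotection.
- A1 must first be built from the parent triphenol by two C-methylations and an acylation, so the count exceeds that of the chosen route.

**Alternative 2:** cut C2–C1′. Protected chromone A3 would take up heptadecylmagnesium bromide A4 in a copper-catalysed enantioselective conjugate addition (CuBr·SMe2, chiral ferrocenyl diphosphine). This would give protected chromanone A5, which is then debenzylated. It was turned down for these reasons: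
- The oxygen substituents of ring A push electron density into C4=O and C2 and lower the acceptor strength.
- The magnesium enolate formed is exactly the C3 enolate from which O1 is expelled.
- A4 needs an odd-numbered C17 halide.
- The route still needs the hexasubstituted arene plus two protecting-group steps.

**Alternative 3:** cut C2–C3. Diazoketone A6, an octadecyl aryl ether, would undergo a 1,6 C–H insertion of its rhodium carbenoid (chiral dirhodium tetracarboxylate) into the OCH2 group. This would close ring B and set C2 from an achiral precursor. The idea is attractive because C2 and the chain come from a C18 alkyl group. It was turned down for these reasons: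
- An acceptor-only carbenoid offers weak enantiocontrol.
- Attack on the ether oxygen (five-membered oxonium ylide, then a [1,2]-shift) competes with insertion.
- The second ortho oxygen needs a group without reactive C–H bonds.
- The three phenols must be differentiated one by one on an arene that has first to be made. The path to A6 costs more than the key step wins.

Key step: step 5

Assumption: the L-valine-derived aluminium triamine catalyst of step 1 is taken to direct attack to the Re face of unbranched aldehydes (S-lactone). If the sense were opposite, the D-valine-derived ligand would be used.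

## Route

**Step 1**
Reactants: 1 octadecanal; 2 acetyl bromide
Product: 4 (4S)-4-heptadecyloxetan-2-one, via ketene 3 (not isolated)
Conditions: AlMe3 (10 mol%), (S,S)-N-benzyl-N,N-bis[3-methyl-2-(trifluoromethylsulfonylamino)butyl]amine (10 mol%), iPr2NEt (1.7 equiv), CH2Cl2, −50 °C
Reagents that add atoms: none
Why: Catalytic asymmetric acyl halide–aldehyde cyclocondensation, a formal [2+2] of ketene 3 (made in the flask from 2 and iPr2NEt) with the aluminium-bound aldehyde, for which unbranched aliphatic aldehydes are standard substrates. The chiral aluminium triamine complex shields one face of 1, so that the ketene carbon (later C3) attacks the Re face and sets C2 as S.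

**Step 2**
Reactants: 4 (4S)-4-heptadecyloxetan-2-one; 5 methyl 2-methyl-3-oxobutanoate
Product: 7 methyl (7S)-7-hydroxy-2-methyl-3,5-dioxotetracosanoate (epimers at C2 of the chain), via keto ester dianion 6 (not isolated)
Conditions: 5 (2.5 equiv), NaH, then n-BuLi, THF, 0 °C; add 4, −78 → −30 °C; AcOH, −78 °C; used crude
Reagents that add atoms: none
Why: Claisen-type acylation of a β-keto ester dianion at its terminal carbon by a lactone; the hard carbanion attacks the strained acyl carbon of 4, so the C–O bond at the stereocentre and its configuration are kept. The excess dianion deprotonates the new 1,3-diketone, which should prevent over-addition and retro-aldol cleavage.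

**Step 3**
Reactants: 8 N,N-dimethylpropanamide
Product: 10 1,1-dimethoxy-N,N-dimethylpropan-1-amine, via methoxyiminium methyl sulfate 9 (not isolated)
Conditions: Me2SO4, neat, 80 °C; then NaOMe, MeOH, 0 °C; distillation
Reagents that add atoms: dimethyl sulfate COS(=O)(=O)OC; sodium methoxide [Na+].[O-]C
Why: Standard amide acetal synthesis: O-methylation of the amide gives the iminium salt 9, and methoxide adds to its carbon.

**Step 4**
Reactants: 7 methyl (7S)-7-hydroxy-2-methyl-3,5-dioxotetracosanoate; 10 1,1-dimethoxy-N,N-dimethylpropan-1-amine
Product: 12 methyl 3-[(2S)-6-ethyl-2-heptadecyl-4-oxo-3,4-dihydro-2H-pyran-5-yl]-2-methyl-3-oxopropanoate, via enaminone 11 (not isolated)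
Conditions: 10 (1.3 equiv), PhMe, rt; then AcOH (20 mol%), 40 °C
Reagents that add atoms: none
Why: Maitland–Japp-type dihydropyranone synthesis: the amide acetal condenses with the most acidic CH2 of 7 (between the two ketones, later C4a) to enaminone 11. The δ-hydroxyl then adds to the enaminone carbon (6-endo-trig) and dimethylamine leaves, closing ring B. The stereocentre is a spectator because its C–O bond is not broken.

**Step 5**
Reactants: 12 methyl 3-[(2S)-6-ethyl-2-heptadecyl-4-oxo-3,4-dihydro-2H-pyran-5-yl]-2-methyl-3-oxopropanoate
Product: 14 (2S)-2-heptadecyl-5,7-dihydroxy-6,8-dimethyl-2,3-dihydro-4H-chromen-4-one, via trione tautomer 13 (not isolated)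
Conditions: LiOtBu (1.2 equiv), THF, 0 °C → rt; then 1 M HCl
Reagents that add atoms: none
Why: Proposed new method: LiOtBu first removes the most acidic proton of 12 (C6–H of the β-keto ester), and proton exchange through the tBuOH formed gives a small equilibrium share of the extended enolate in which a CH2 proton of the 6-ethyl group (C8) is lost, a position made acidic in a vinylogous way by both C4=O and C5=O. C8 of this enolate attacks the ester carbon C7, methoxide leaves to give trione 13, and two enolisations deliver aromatic ring A, whose phenoxide makes the sequence irreversible. The closest known reaction types are the Claisen/Dieckmann cyclisation of 3,5,7-triketo esters to acylphloroglucinols, the closure of δ-keto esters to cyclohexane-1,3-diones and the Claisen condensations of the vinylogously acidic 2-methyl group of chromones; new is the 5-acyl-6-alkyl-2,3-dihydropyran-4-one as the carbon acid. Ring A closes in a 6-(enolendo)-exo-trig mode, and the ring-fixed cis arrangement of the ethyl group and the C5 acyl group on C4a=C8a holds C8 and C7 within bonding distance. No stereocentre is formed; C2 keeps its S configuration because the C2–O1 bond is never broken and because all species are anionic under the conditions, so that a second deprotonation at C3 and the expulsion of O1 as part of a dianion are both disfavoured. The step needs C-acylation at C8 rather than O-acylation at O4 (which would lead to an isomeric 4-hydroxy-2-pyranone): lithium chelation between O4 and O5 masks O4 and turns the C6–C7 arm toward C8, and only the C-acylation ends in an aromatic sink. C3 cannot compete as nucleophile, since it is far less acidic and its attack on C7 would give a bicyclo[3.3.1]nonane with a bridgehead double bond.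

## Compound list

1 | octadecanal | CCCCCCCCCCCCCCCCCC=O | starting material
2 | acetyl bromide | CC(=O)Br | starting material
3 | ketene | C=C=O | intermediate
4 | (4S)-4-heptadecyloxetan-2-one | CCCCCCCCCCCCCCCCC[C@H]1CC(=O)O1 | intermediate
5 | methyl 2-methyl-3-oxobutanoate | CC(=O)C(C)C(=O)OC | starting material
6 | sodium lithium dianion of methyl 2-methyl-3-oxobutanoate | [Na+].[Li+].[CH2-]C([O-])=C(C)C(=O)OC | intermediate
7 | methyl (7S)-7-hydroxy-2-methyl-3,5-dioxotetracosanoate | CCCCCCCCCCCCCCCCC[C@H](O)CC(=O)CC(=O)C(C)C(=O)OC | intermediate
8 | N,N-dimethylpropanamide | CCC(=O)N(C)C | starting material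
9 | 1-methoxy-N,N-dimethylpropan-1-iminium methyl sulfate | CCC(OC)=[N+](C)C.COS(=O)(=O)[O-] | intermediate
10 | 1,1-dimethoxy-N,N-dimethylpropan-1-amine | CCC(OC)(OC)N(C)C | intermediate
11 | methyl (7S)-4-[1-(dimethylamino)propylidene]-7-hydroxy-2-methyl-3,5-dioxotetracosanoate | CCCCCCCCCCCCCCCCC[C@H](O)CC(=O)C(=C(CC)N(C)C)C(=O)C(C)C(=O)OC | intermediate
12 | methyl 3-[(2S)-6-ethyl-2-heptadecyl-4-oxo-3,4-dihydro-2H-pyran-5-yl]-2-methyl-3-oxopropanoate | CCCCCCCCCCCCCCCCC[C@H]1CC(=O)C(C(=O)C(C)C(=O)OC)=C(CC)O1 | intermediate
13 | (2S)-2-heptadecyl-6,8-dimethyl-2,3-dihydrochromene-4,5,7(6H,8H)-trione | CCCCCCCCCCCCCCCCC[C@H]1CC(=O)C2=C(O1)C(C)C(=O)C(C)C2=O | intermediate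
14 | (2S)-2-heptadecyl-5,7-dihydroxy-6,8-dimethyl-2,3-dihydro-4H-chromen-4-one | CCCCCCCCCCCCCCCCC[C@H]1CC(=O)c2c(O)c(C)c(O)c(C)c2O1 | target

## Step count and least certain steps

Total step count: 5. Longest linear sequence: 4 (steps 1, 2, 4, 5). Step 3 is a one-step side branch.

**Step 5 (key step, proposed new method).**
- Most likely failures:
  - acylation through O4 instead of C8, because the extended enolate is ambident;
  - stalling, because the resting enolate at C6 is conjugated with the ester and lowers its electrophilicity;
  - retro-Claisen loss of the C5 acyl group;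
  - slow loss of enantiopurity by retro-oxa-Michael opening, if long reaction times or heating become necessary.
- Fallback (pericyclic and neutral instead of ionic; sets out from 4, returns at 13):
  - 4 is opened as in step 2 with the dianion of commercial tert-butyl 2-methyl-3-oxobutanoate to give tert-butyl (7S)-7-hydroxy-2-methyl-3,5-dioxotetracosanoate F1.
  - Condensation of F1 with 10 as in step 4 gives tert-butyl 3-[(2S)-6-ethyl-2-heptadecyl-4-oxo-3,4-dihydro-2H-pyran-5-yl]-2-methyl-3-oxopropanoate F2.
  - Heating F2 in toluene or xylene (110–140 °C) should expel tert-butanol. This is the known thermal route from tert-butyl β-keto esters to α-oxoketenes, and it gives the α-oxoketene (2S)-6-ethyl-2-heptadecyl-5-(2-methyl-3-oxoprop-2-enoyl)-2,3-dihydropyran-4-one F3.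
  - A [1,5]-hydrogen shift from the ethyl CH2 to O5 makes F3 a dienylketene. Its 6π electrocyclisation, the known last stage of the Danheiser benzannulation, leads to 13 and hence to 14. No enolate is ever present at C3.

**Step 4.**
- Most likely failures:
  - cyclodehydration of the δ-hydroxy diketone onto the C5 ketone before the condensation takes place;
  - O-methylation of the enols by the amide acetal;
  - incomplete displacement of dimethylamine at the crowded, tetrasubstituted enaminone carbon;
  - amine-induced opening of ring B, with erosion at C2.
- Fallback (C-acylation and acid instead of orthoamide condensation; sets out from 7, returns at 12):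
  - 7 is C-propanoylated at the central carbon through its magnesium chelate (MgCl2, pyridine, propanoyl chloride, CH2Cl2) to give methyl (7S)-7-hydroxy-2-methyl-3,5-dioxo-4-propanoyltetracosanoate F4.
  - F4 is closed by catalytic TsOH (cyclodehydration of the hydroxyl group onto the less hindered propanoyl carbonyl) to give 12.

**Step 2.**
- Most likely failures:
  - proton transfer from the α-CH2 of the lactone to the strongly basic dianion instead of addition;
  - retro-aldol cleavage on warming;
  - cyclodehydration of 7 during isolation.
- Fallback (protected, unstrained acyl donor; sets out from 4, returns at 7):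
  - 4 is opened with MeNH(OMe)·HCl/Me2AlCl to give (3S)-3-hydroxy-N-methoxy-N-methylicosanamide F5.
  - F5 is silylated (TBSCl, imidazole) to give (3S)-3-(tert-butyldimethylsilyloxy)-N-methoxy-N-methylicosanamide F6.
  - F6 is coupled with 6 to give methyl (7S)-7-(tert-butyldimethylsilyloxy)-2-methyl-3,5-dioxotetracosanoate F7.
  - F7 is desilylated with buffered HF·pyridine to give 7.

**Step 1.**
- Most likely failures:
  - poor solubility of the waxy C18 aldehyde at −50 °C, so that ketene dimerisation and aldehyde self-condensation outrun the cyclocondensation;
  - lower facial selectivity if the temperature has to be raised.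
- Fallback (acyclic acetate aldol instead of a β-lactone; sets out from 1, returns at 7):
  - A Ti(OiPr)4/BINOL-catalysed Mukaiyama aldol of 1 with 1-(tert-butylsulfanyl)-1-(trimethylsilyloxy)ethene, followed by an acidic work-up, gives S-tert-butyl (3S)-3-hydroxyicosanethioate F8.
  - F8 acylates an excess of dianion 6 directly to give 7.

## Further compounds

F1 | step 5 | tert-butyl (7S)-7-hydroxy-2-methyl-3,5-dioxotetracosanoate | CCCCCCCCCCCCCCCCC[C@H](O)CC(=O)CC(=O)C(C)C(=O)OC(C)(C)C
F2 | step 5 | tert-butyl 3-[(2S)-6-ethyl-2-heptadecyl-4-oxo-3,4-dihydro-2H-pyran-5-yl]-2-methyl-3-oxopropanoate | CCCCCCCCCCCCCCCCC[C@H]1CC(=O)C(C(=O)C(C)C(=O)OC(C)(C)C)=C(CC)O1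
F3 | step 5 | (2S)-6-ethyl-2-heptadecyl-5-(2-methyl-3-oxoprop-2-enoyl)-2,3-dihydropyran-4-one | CCCCCCCCCCCCCCCCC[C@H]1CC(=O)C(C(=O)C(C)=C=O)=C(CC)O1
F4 | step 4 | methyl (7S)-7-hydroxy-2-methyl-3,5-dioxo-4-propanoyltetracosanoate | CCCCCCCCCCCCCCCCC[C@H](O)CC(=O)C(C(=O)CC)C(=O)C(C)C(=O)OC
F5 | step 2 | (3S)-3-hydroxy-N-methoxy-N-methylicosanamide | CCCCCCCCCCCCCCCCC[C@H](O)CC(=O)N(C)OC
F6 | step 2 | (3S)-3-(tert-butyldimethylsilyloxy)-N-methoxy-N-methylicosanamide | CCCCCCCCCCCCCCCCC[C@H](O[Si](C)(C)C(C)(C)C)CC(=O)N(C)OC
F7 | step 2 | methyl (7S)-7-(tert-butyldimethylsilyloxy)-2-methyl-3,5-dioxotetracosanoate | CCCCCCCCCCCCCCCCC[C@H](O[Si](C)(C)C(C)(C)C)CC(=O)CC(=O)C(C)C(=O)OC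
F8 | step 1 | S-tert-butyl (3S)-3-hydroxyicosanethioate | CCCCCCCCCCCCCCCCC[C@H](O)CC(=O)SC(C)(C)C
A1 | alternative 1 | 1-(2,4,6-trihydroxy-3,5-dimethylphenyl)ethan-1-one | CC(=O)c1c(O)c(C)c(O)c(C)c1O
A2 | alternative 1 | (E)-1-(2,4,6-trihydroxy-3,5-dimethylphenyl)icos-2-en-1-one | CCCCCCCCCCCCCCCCC/C=C/C(=O)c1c(O)c(C)c(O)c(C)c1O
A3 | alternative 2 | 5,7-bis(benzyloxy)-6,8-dimethyl-4H-chromen-4-one | O=C1C=COc2c(C)c(OCc3ccccc3)c(C)c(OCc3ccccc3)c12
A4 | alternative 2 | heptadecylmagnesium bromide | CCCCCCCCCCCCCCCCC[Mg]Br
A5 | alternative 2 | (2S)-5,7-bis(benzyloxy)-2-heptadecyl-6,8-dimethyl-2,3-dihydro-4H-chromen-4-one | CCCCCCCCCCCCCCCCC[C@H]1CC(=O)c2c(OCc3ccccc3)c(C)c(OCc3ccccc3)c(C)c2O1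
A6 | alternative 3 | 1-[4-(benzyloxy)-2-methoxy-3,5-dimethyl-6-(octadecyloxy)phenyl]-2-diazoethan-1-one | CCCCCCCCCCCCCCCCCCOc1c(C)c(OCc2ccccc2)c(C)c(OC)c1C(=O)C=[N+]=[N-]
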